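Late in both runs the product stops climbing, and that level is what we have to forecast for Wednesday's flask.

| setting | Wednesday's | Friday's | flask |
|---|---|---|---|
| substrate | 0.10 M | 0.10 M | 0.10 M |
| coupling partner | 0.060 M | 0.030 M | 0.0600 M |
| temperature | 100 °C | 106 °C | 100 °C |
| remark | the very flask that is asked about, followed so far | run made earlier |  |
| time |  |  | 8.0 d |

Wednesday's run (percent of the substrate charged)

| time / d | product / % |
|---|---|
| 0.625 | 57.1 |
| 1.67 | 59.6 |
| 3.00 | 61.4 |
| 8.00 | 59.1 |

Friday's run (percent of the substrate charged)

| time / h | product / % |
|---|---|
| 3.00 | 25.4 |
| 8.00 | 31.6 |
| 20.0 | 30.0 |
| 40.0 | 29.6 |

(readings scatter by 1 percentage point)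

- epsilon: at 8.0 d add coupling partner, 100% of the amount charged, then wait 4.0 d
- delta: at 8.0 d raise the temperature by 25 K, then wait 4.0 d
- gamma: change nothing and wait 4.0 d more
- beta: at 8.0 d take out 90% of the product then present, then wait 4.0 d

* product, in percent of the substrate first charged, at 8.0 d
* the option that brings most further product ("none" if no option brings more than 2 percentage points) (epsilon / delta / gamma / beta / none)
* product present, with what was taken out counted in, in percent of the substrate first charged, after epsilon
* product present, with what was taken out counted in, in percent of the substrate first charged, after delta

- product that was removed still counts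
- the numbers in the tables scatter by 1 percentage point (one standard deviation)
- additions bring no volume worth counting

Which given numbers must we know well? Take the time first. Wednesday's flask reads 59.6% at 1.67 d and 59.1% at 8.00 d, which differ by 0.5 percentage points, with a scatter of 1 point on each reading, so the time need not be exact. Nor need the rate be known well: the reading is already 57.1% at 0.625 d, and 8.0 d is 12.8 times that time. Temperature comes next: Friday's run stood at 106 °C and Wednesday's at 100 °C, yet the levels still follow the partner charge. The partner charge has to be known well: Friday's run had half the coupling partner and read half the product at its last reading, 29.6% against 59.1%, though the two runs differ in temperature as well. The substrate charge, 0.10 M in both runs, is the divisor of every percentage, so it must be known just as well.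

So we need a ratio of two charges. For this flask 60.0% is the partner ceiling, c(coupling partner) divided by c(substrate) as charged, one product per partner. The coupling partner is the limiting reagent, since its charge is smaller. Friday's charges give 30.0% by the same ratio. We therefore expect 60.0% now, and the same after waiting, heating or taking out product, since none of these changes the ceiling. Adding partner lifts the ratio past the substrate, so our figure after epsilon is 100%.

The forecast gives 60% now, epsilon as best, 99% after epsilon, a little under our figure, and 60% after delta, holding that the reaction “stops because the partner runs out”.

The flask gives 60.0% at 8.0 d, the ceiling of 60.0%, and epsilon is best with 100%, while delta gives 60.0%; the forecast is right within its margins.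

    2 substrate ⇌ resting dimer, settled at all times (K = 35.0 M⁻¹, ΔH = −1.00 kJ mol⁻¹)
    substrate + coupling partner → product (k = 13.0 M⁻¹ h⁻¹, Ea = 85.0 kJ mol⁻¹)
    (constants at 100 °C)

The coupling partner's half-life by its step with substrate is 0.088 d at 0.0797 d, far shorter than the 8.0 d of the flask. At 8.00 d the flask holds 0% of that partner. For the neighbour flask with 0.015 M of partner the ceiling is 15.0%, and that flask stands at 15.0%.

All runs are calculated for substances that don't exist, and the scatter is random.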